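**Retrosynthetic overview** (lactone locants: O1, C2 = ring C=O, C3 = CH–CH3, C4 = CH–CO2H, C5 = CH–chain)
1. Late disconnections: the chain ketone goes back to a terminal alkene (cross-metathesis with an ω-alkenyl methyl ketone, then hydrogenation), and the C3 methyl to an alkylation of the acid dianion anti to the C4 carboxylate.
2. Key disconnection C3–C4: the five-membered ring is made from a six-membered 3-diazo-2,3-dihydro-4H-pyran-4-one by photochemical Wolff ring contraction. C3 migrates from the ring ketone carbon to the diazo carbon C4, N2 is extruded, and the old ring ketone becomes the C4 carboxyl group.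
3. Enabling feature: the exocyclic carboxyl carbon on C4 is flanked by C3 (bonded to C2–O1) and by C5 (bonded to O1). Put back between C3 and C4 it completes the ring O1–C2=C3–C(=O)–C4–C5, a hetero-Diels–Alder-type adduct of the chain aldehyde with a 1-methoxy-3-silyloxybutadiene, in which C4 is the only enolisable carbon.
4. Ring order and stereo relay: dihydropyranone (catalysis sets C5), then ring-contracted 2,3-dihydrofuran acid (C4 set cis to the chain by protonation of the ketene hydrate), then oxidation of C2 to the lactone, then C3 methylation.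

Key step: step 3

Assumption (chemistry): (R)-BINOL with Ti(OiPr)4 is taken to direct attack to the Re face of the aldehyde, as is usual for this ligand antipode; if the sense proves opposite, (S)-BINOL is used.

**Step 1**
Reactants: 1 undec-10-enal; 2 (E)-1-methoxy-3-(trimethylsilyloxy)buta-1,3-diene
Product: 4 (S)-2-(dec-9-en-1-yl)-2,3-dihydro-4H-pyran-4-one, via silyl aldol adduct 3 (not isolated)
Conditions: (R)-BINOL (20 mol%), Ti(OiPr)4 (10 mol%), 4 Å MS, Et2O, −20 °C; then CF3CO2H, CH2Cl2, 0 °C
Reagents that add atoms: none
Why: Titanium–BINOL-catalysed Mukaiyama aldol addition of the silyloxydiene followed by acid-promoted cyclisation with loss of methanol (a formal hetero-Diels–Alder reaction, precedented for unbranched aliphatic aldehydes) builds the six-membered ring and sets the one catalyst-controlled stereocenter, the future C5, by Re-face attack on 1 (2S in 4); the remote terminal alkene is inert.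

**Step 2**
Reactants: 4 (S)-2-(dec-9-en-1-yl)-2,3-dihydro-4H-pyran-4-one
Product: 6 (S)-2-(dec-9-en-1-yl)-3-diazo-2,3-dihydro-4H-pyran-4-one, via trifluoroacetyl ketone 5 (not isolated)
Conditions: LiN(SiMe3)2, THF, −78 °C, then CF3CO2CH2CF3; aq. HCl work-up; then MsN3, Et3N, H2O (1 equiv), MeCN, 20 °C
Reagents that add atoms: methanesulfonyl azide CS(=O)(=O)N=[N+]=[N-]; 2,2,2-trifluoroethyl trifluoroacetate FC(F)(F)COC(=O)C(F)(F)F (its acyl group is carried only by 5)
Why: Detrifluoroacetylative diazo transfer via the kinetic lithium enolate, the standard route to α'-diazo-α,β-unsaturated ketones, can only engage the ring CH2 next to the stereocenter because the other α-carbon is the vinylogous-ester CH, so the diazo group lands on the future C4; no stereocenter is formed and the 2S center is not enolisable.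

**Step 3**
Reactants: 6 (S)-2-(dec-9-en-1-yl)-3-diazo-2,3-dihydro-4H-pyran-4-one
Product: 9 (2S,3S)-2-(dec-9-en-1-yl)-2,3-dihydrofuran-3-carboxylic acid, via vinylketene 7 (not isolated), via ketene hydrate 8 (not isolated)
Conditions: hν (365 nm), THF/H2O (9:1), 0.02 M, 10 °C
Reagents that add atoms: water O
Why: Direct irradiation of the s-cis-locked cyclic α-diazo ketone expels N2 with concerted 1,2-shift of the vinylic carbon (future C3) from the ring ketone carbon to the diazo carbon (future C4), giving ring-contracted vinylketene 7; water adds to the ketene to give ene-1,1-diol 8, which ketonises by protonation at C4. The closest known reaction type is the photochemical Wolff ring contraction of cyclic α-diazo ketones with aqueous trapping (3-diazochroman-4-ones to 2,3-dihydrobenzofuran-3-carboxylic acids; α'-diazo enones to vinylketenes). The five-membered ring is closed by ring contraction, an intra-ring 1,2-migration that forms C3–C4 while the former ring ketone is pushed out as the exocyclic carboxyl carbon, not by an exo or endo attack. The new stereocenter C4 is set in the ketonisation of 8: allylic strain with the exocyclic C(OH)2 group holds the C5 chain pseudoaxial, so the proton should enter anti to it and the carboxyl group should end cis to the chain (3S in 9, the kinetic and less stable epimer); C5 is not touched. The step needs the Wolff shift to outrun the 1,2-hydride shift from C5 that would give the 4-pyranone, which direct photolysis of a diazo ketone fixed in the s-cis geometry (no metal catalyst, no heat) should secure, and it needs α- rather than γ-protonation of 8, which is favoured because α-protonation delivers the carboxylic acid directly.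

**Step 4**
Reactants: 9 (2S,3S)-2-(dec-9-en-1-yl)-2,3-dihydrofuran-3-carboxylic acid
Product: 11 (2S,3S)-2-(dec-9-en-1-yl)-5-oxotetrahydrofuran-3-carboxylic acid, via lactol 10 (not isolated)
Conditions: HCl (cat.), MeCN/H2O, 20 °C; then TEMPO (10 mol%), PhI(OAc)2, 20 °C
Reagents that add atoms: water O
Why: Acid-catalysed hydration of the cyclic enol ether to the lactol, followed by oxoammonium (TEMPO/PhI(OAc)2) oxidation of the lactol, raises C2 to the lactone level by two standard operations; C4 is α only to the carboxylic acid and should not epimerise, and the terminal alkene is untouched.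

**Step 5**
Reactants: 11 (2S,3S)-2-(dec-9-en-1-yl)-5-oxotetrahydrofuran-3-carboxylic acid
Product: 13 (2S,3S,4S)-2-(dec-9-en-1-yl)-4-methyl-5-oxotetrahydrofuran-3-carboxylic acid, via disodium dianion 12 (not isolated)
Conditions: NaN(SiMe3)2 (2.3 equiv), THF, −78 °C; MeI, −78 to −40 °C; 1 M HCl
Reagents that add atoms: iodomethane CI
Why: Alkylation of the carboxylate/lactone-enolate dianion, the established endgame for α-methyl paraconic acids: MeI attacks C3 from the face anti to the C4 carboxylate, which is also the face anti to the C5 chain, so the new center should be 3,4-trans (4S in furan numbering), while the carboxylate keeps C4–H from being deprotonated.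

**Step 6**
Reactants: 13 (2S,3S,4S)-2-(dec-9-en-1-yl)-4-methyl-5-oxotetrahydrofuran-3-carboxylic acid; 14 hept-6-en-2-one
Product: 15 (2S,3S,4S)-4-methyl-5-oxo-2-(14-oxopentadec-9-en-1-yl)tetrahydrofuran-3-carboxylic acid (E/Z mixture)
Conditions: second-generation Grubbs catalyst RuCl2(=CHPh)(PCy3)(H2IMes) (5 mol%), 14 (4 equiv), CH2Cl2, 40 °C
Reagents that add atoms: none
Why: Olefin cross-metathesis of two unhindered terminal alkenes; an excess of 14 biases the statistical mixture toward the cross product, the free acid is tolerated, and the E/Z mixture does not matter because the alkene is reduced next.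

**Step 7**
Reactants: 15 (2S,3S,4S)-4-methyl-5-oxo-2-(14-oxopentadec-9-en-1-yl)tetrahydrofuran-3-carboxylic acid
Product: 16 (2S,3S,4S)-4-methyl-5-oxo-2-(14-oxopentadecyl)tetrahydrofuran-3-carboxylic acid
Conditions: H2 (1 atm), Pd/C, EtOAc, 20 °C
Reagents that add atoms: none
Why: Heterogeneous hydrogenation saturates the isolated 1,2-disubstituted alkene without touching ketone, lactone or acid and without affecting any stereocenter, giving the target.

**Compound list**
1 | undec-10-enal | C=CCCCCCCCCC=O | starting material
2 | (E)-1-methoxy-3-(trimethylsilyloxy)buta-1,3-diene | CO/C=C/C(=C)O[Si](C)(C)C | starting material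
3 | silyl aldol adduct: (S,E)-1-methoxy-5-(trimethylsilyloxy)pentadeca-1,14-dien-3-one [not isolated] | C=CCCCCCCCC[C@H](O[Si](C)(C)C)CC(=O)/C=C/OC | intermediate
4 | (S)-2-(dec-9-en-1-yl)-2,3-dihydro-4H-pyran-4-one | C=CCCCCCCCC[C@@H]1OC=CC(=O)C1 | intermediate
5 | trifluoroacetyl ketone: (2S)-2-(dec-9-en-1-yl)-3-(2,2,2-trifluoroacetyl)-2,3-dihydro-4H-pyran-4-one, C3 epimers/enol [not isolated] | C=CCCCCCCCC[C@@H]1OC=CC(=O)C1C(=O)C(F)(F)F | intermediate
6 | (S)-2-(dec-9-en-1-yl)-3-diazo-2,3-dihydro-4H-pyran-4-one | C=CCCCCCCCC[C@@H]1OC=CC(=O)C1=[N+]=[N-] | intermediate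
7 | vinylketene: (S)-[2-(dec-9-en-1-yl)furan-3(2H)-ylidene]methanone [not isolated] | C=CCCCCCCCC[C@@H]1OC=CC1=C=O | intermediate
8 | ketene hydrate: (S)-[2-(dec-9-en-1-yl)furan-3(2H)-ylidene]methanediol [not isolated] | C=CCCCCCCCC[C@@H]1OC=CC1=C(O)O | intermediate
9 | (2S,3S)-2-(dec-9-en-1-yl)-2,3-dihydrofuran-3-carboxylic acid | C=CCCCCCCCC[C@@H]1OC=C[C@@H]1C(=O)O | intermediate
10 | lactol: (2S,3S)-2-(dec-9-en-1-yl)-5-hydroxytetrahydrofuran-3-carboxylic acid, anomers [not isolated] | C=CCCCCCCCC[C@@H]1OC(O)C[C@@H]1C(=O)O | intermediate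
11 | (2S,3S)-2-(dec-9-en-1-yl)-5-oxotetrahydrofuran-3-carboxylic acid | C=CCCCCCCCC[C@@H]1OC(=O)C[C@@H]1C(=O)O | intermediate
12 | disodium dianion: disodium (2S,3S)-2-(dec-9-en-1-yl)-5-oxido-2,3-dihydrofuran-3-carboxylate [not isolated] | C=CCCCCCCCC[C@@H]1OC([O-])=C[C@@H]1C(=O)[O-].[Na+].[Na+] | intermediate
13 | (2S,3S,4S)-2-(dec-9-en-1-yl)-4-methyl-5-oxotetrahydrofuran-3-carboxylic acid | C=CCCCCCCCC[C@@H]1OC(=O)[C@@H](C)[C@@H]1C(=O)O | intermediate
14 | hept-6-en-2-one | CC(=O)CCCC=C | starting material
15 | (2S,3S,4S)-4-methyl-5-oxo-2-(14-oxopentadec-9-en-1-yl)tetrahydrofuran-3-carboxylic acid (E/Z) | CC(=O)CCCC=CCCCCCCCC[C@@H]1OC(=O)[C@@H](C)[C@@H]1C(=O)O | intermediate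
16 | (2S,3S,4S)-4-methyl-5-oxo-2-(14-oxopentadecyl)tetrahydrofuran-3-carboxylic acid | CC(=O)CCCCCCCCCCCCC[C@@H]1OC(=O)[C@@H](C)[C@@H]1C(=O)O | target

**Totals**
Total steps: 7. Longest linear sequence: 7 (from 1).

**Steps most likely to fail, with fallbacks**

Step 3 (key step). What may go wrong: loss of N2 with 1,2-hydride shift and aromatisation to the 4-pyranone instead of the Wolff shift; γ-protonation of the ketene hydrate, which moves the double bond into conjugation and erases C4; or poor facial selectivity in the protonation. The fallback sets out from 1 and comes back at 11, and builds C3–C4 by enolate alkylation of a β-lactone instead of by ring contraction. Cyclocondensation of 1 with acetyl chloride (O-trimethylsilylquinidine or its pseudoenantiomer, whichever gives 4S; LiClO4, iPr2NEt, CH2Cl2/Et2O, −78 °C) would give (S)-4-(dec-9-en-1-yl)oxetan-2-one F1. Its lithium enolate (LiN(iPr)2, THF, −78 °C) would be alkylated by tert-butyl bromoacetate anti to the chain to give tert-butyl 2-[(3S,4S)-4-(dec-9-en-1-yl)-2-oxooxetan-3-yl]acetate F2. CF3CO2H would free 2-[(3S,4S)-4-(dec-9-en-1-yl)-2-oxooxetan-3-yl]acetic acid F3. Aqueous NaOH would open the β-lactone at the acyl–oxygen bond to (2S)-2-[(1S)-1-hydroxyundec-10-en-1-yl]butanedioic acid F4 (as its salt), and acidification would close the five-membered lactone to 11. The trans β-lactone maps onto the 4,5-cis γ-lactone because the ring oxygen changes partner from the carboxyl carbon to the acetic acid carbon.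

Step 2. What may go wrong: retro-oxa-Michael opening or racemisation of the lithium enolate of 4, or O- instead of C-trifluoroacetylation. The fallback sets out from 4 and comes back at 6 and avoids the enolate. Heating 4 with Me2NCH(OMe)2 (toluene, 90 °C) would give the enaminone (S)-2-(dec-9-en-1-yl)-3-[(dimethylamino)methylidene]-2,3-dihydro-4H-pyran-4-one F5. Diazo transfer to the enaminone with tosyl azide (CH2Cl2, 20 °C) would give 6 with loss of the N-sulfonyl formamidine.

Step 1. What may go wrong: insufficient enantioselectivity with the unbranched aldehyde, or oligomerisation of the diene. The fallback sets out from 1 and comes back at 4, and replaces the diene addition by a direct ynone aldol. Addition of 4-(trimethylsilyl)but-3-yn-2-one to 1 under dinuclear zinc catalysis (Et2Zn, ProPhenol antipode chosen for 5S, THF, 0 °C) would give (S)-5-hydroxy-1-(trimethylsilyl)pentadec-14-en-1-yn-3-one F6. K2CO3 in MeOH would remove the silyl group and add methanol to the ynone to give (S,E)-5-hydroxy-1-methoxypentadeca-1,14-dien-3-one F7. CF3CO2H would cyclise F7 to 4 with loss of methanol.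

**Further compounds**
F1 | step 3 | (S)-4-(dec-9-en-1-yl)oxetan-2-one | C=CCCCCCCCC[C@@H]1OC(=O)C1
F2 | step 3 | tert-butyl 2-[(3S,4S)-4-(dec-9-en-1-yl)-2-oxooxetan-3-yl]acetate | C=CCCCCCCCC[C@@H]1OC(=O)[C@H]1CC(=O)OC(C)(C)C
F3 | step 3 | 2-[(3S,4S)-4-(dec-9-en-1-yl)-2-oxooxetan-3-yl]acetic acid | C=CCCCCCCCC[C@@H]1OC(=O)[C@H]1CC(=O)O
F4 | step 3 | (2S)-2-[(1S)-1-hydroxyundec-10-en-1-yl]butanedioic acid | C=CCCCCCCCC[C@H](O)[C@H](CC(=O)O)C(=O)O
F5 | step 2 | (S)-2-(dec-9-en-1-yl)-3-[(dimethylamino)methylidene]-2,3-dihydro-4H-pyran-4-one | C=CCCCCCCCC[C@@H]1OC=CC(=O)C1=CN(C)C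
F6 | step 1 | (S)-5-hydroxy-1-(trimethylsilyl)pentadec-14-en-1-yn-3-one | C=CCCCCCCCC[C@H](O)CC(=O)C#C[Si](C)(C)C
F7 | step 1 | (S,E)-5-hydroxy-1-methoxypentadeca-1,14-dien-3-one | C=CCCCCCCCC[C@H](O)CC(=O)/C=C/OC
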